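**Retrosynthetic overview**

1. The target is a 14-membered carbocycle (ring A) fused trans at C1–C2 to an α-methylene-γ-butyrolactone (ring B). The feature that makes the key step possible is the ring-A segment C10(O)–C11=C12(CH3)–C13H2–C14(O): an E-trisubstituted olefin flanked 1,5 by two carbinols, which is the retron of a 4-oxygenated but-2-yne. As an alkyne (C11≡C12) it has no geometry to control, and a C13 carbonate turns it into an allenylindium (metal on C11) that can reach a C14 aldehyde only through C13.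
2. Key disconnection C13–C14: ring-closing allenylmetal addition to the C14 formyl group, with C14 set by the trans-lactone stereocentres C1/C2. The new C14–OH then steers a trans-hydrostannation that places tin on C12, and a methyl-Stille coupling gives the (11E)-olefin.
3. Seco-aldehyde: ring B by a stereospecific tandem allylboration–lactonization at C1–C2. The C2–C13 chain comes from two iterative vinylogous Mukaiyama aldol additions of a prenal dienolate (C9–C10, then C5–C6) to an ynal made from but-2-yne-1,4-diol.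
4. Ring order: ring B first (step 11), then ring A (step 14).

Key step: step 14

Remark on numbering: cembrane numbering is used for the lactone-bearing intermediates. C1 is the ring-fusion CH, C2 the lactone O–CH, C14 the carbinol next to C1, C15/C16/C17 the lactone α-carbon, carbonyl and exocyclic CH2, and C18–C20 the methyls on C4, C8 and C12.

Assumption: the D-tryptophan-derived oxazaborolidinone (steps 4 and 6) is taken to deliver the (S)-carbinols. If the sense of induction is the reverse, the antipodal controller is used and nothing else changes. The enantiomer of the 8-phenylmenthyl ester (step 11) that gives the (1S,2S)-lactone is chosen by trial.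

**Route**

Step 1
Reactants: 1 but-2-yne-1,4-diol
Product: 2 4-hydroxybut-2-yn-1-yl methyl carbonate
Conditions: ClCO2Me (0.35 equiv), pyridine, CH2Cl2–THF, 0 °C (diol in excess)
Reagents that add atoms: methyl chloroformate, COC(=O)Cl
Why: Statistical mono-acylation of the symmetrical diol used in excess should give the mono-carbonate, which is carried through the route as the latent C13 leaving group.

Step 2
Reactants: 2 4-hydroxybut-2-yn-1-yl methyl carbonate
Product: 3 methyl 4-oxobut-2-yn-1-yl carbonate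
Conditions: activated MnO2, CH2Cl2, rt
Reagents that add atoms: none
Why: MnO2 oxidation of a propargylic alcohol should stop cleanly at the ynal under neutral conditions.

Step 3
Reactants: 4 3-methylbut-2-enal (prenal)
Product: 5 tert-butyl(dimethyl){[(1E)-3-methylbuta-1,3-dien-1-yl]oxy}silane
Conditions: TBSOTf, Et3N, Et2O, 0 °C
Reagents that add atoms: tert-butyldimethylsilyl trifluoromethanesulfonate, CC(C)(C)[Si](C)(C)OS(=O)(=O)C(F)(F)F
Why: Soft enolization with γ-deprotonation and O-silylation should give the silyl dienol ether, the dienolate equivalent of prenal.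

Step 4
Reactants: 3 methyl 4-oxobut-2-yn-1-yl carbonate; 5 tert-butyl(dimethyl){[(1E)-3-methylbuta-1,3-dien-1-yl]oxy}silane
Product: 6 methyl (4S,6E)-4-hydroxy-6-methyl-8-oxooct-6-en-2-yn-1-yl carbonate
Conditions: N-tosyl-D-tryptophan-derived B-phenyl-1,3,2-oxazaborolidin-5-one (30 mol %), i-PrOH (1.1 equiv), EtCN, −78 °C
Reagents that add atoms: none
Why: In this vinylogous Mukaiyama aldol reaction the chiral boron Lewis acid activates the ynal and the dienol ether attacks through its γ-carbon in the s-trans form, so the C9–C10 bond, the (10S)-carbinol (catalyst control) and the (7E)-enal should arise together.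

Step 5
Reactants: 6 methyl (4S,6E)-4-hydroxy-6-methyl-8-oxooct-6-en-2-yn-1-yl carbonate
Product: 7 methyl (4S,6E)-6-methyl-8-oxo-4-(triethylsilyloxy)oct-6-en-2-yn-1-yl carbonate
Conditions: TESCl, imidazole, CH2Cl2, 0 °C
Reagents that add atoms: chlorotriethylsilane, CC[Si](Cl)(CC)CC
Why: Silylation gives a labile, non-leaving ether at C10, which is needed later so that the allenylmetal cannot β-eliminate and so that C10 can be unmasked before C6.

Step 6
Reactants: 7 methyl (4S,6E)-6-methyl-8-oxo-4-(triethylsilyloxy)oct-6-en-2-yn-1-yl carbonate; 5 tert-butyl(dimethyl){[(1E)-3-methylbuta-1,3-dien-1-yl]oxy}silane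
Product: 8 methyl (4S,6E,8S,10E)-8-hydroxy-6,10-dimethyl-12-oxo-4-(triethylsilyloxy)dodeca-6,10-dien-2-yn-1-yl carbonate
Conditions: N-tosyl-D-tryptophan-derived B-phenyl-1,3,2-oxazaborolidin-5-one (30 mol %), i-PrOH (1.1 equiv), EtCN, −78 °C
Reagents that add atoms: none
Why: A second, iterative vinylogous Mukaiyama aldol reaction (1,2-addition to the enal) should form the C5–C6 bond, the (6S)-carbinol under the same catalyst control (C10 is too remote to interfere) and the (3E)-enal.

Step 7
Reactants: 8 methyl (4S,6E,8S,10E)-8-hydroxy-6,10-dimethyl-12-oxo-4-(triethylsilyloxy)dodeca-6,10-dien-2-yn-1-yl carbonate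
Product: 9 methyl (4S,6E,8S,10E)-8-(tert-butyldimethylsilyloxy)-6,10-dimethyl-12-oxo-4-(triethylsilyloxy)dodeca-6,10-dien-2-yn-1-yl carbonate
Conditions: TBSCl, imidazole, DMF, rt
Reagents that add atoms: tert-butyl(chloro)dimethylsilane, CC(C)(C)[Si](C)(C)Cl
Why: Silylation puts the robust TBS group on C6 (free OH in the target), orthogonal to the TES group on C10 (acetate in the target).

Step 8
Reactants: 10 1-methoxy-4-[(prop-2-yn-1-yloxy)methyl]benzene (PMB propargyl ether)
Product: 11 4-[(4-methoxybenzyl)oxy]but-2-ynoic acid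
Conditions: n-BuLi, THF, −78 °C; CO2 (g); then 1 M HCl
Reagents that add atoms: carbon dioxide, O=C=O
Why: Carboxylation of the lithium acetylide should give the ynoic acid that supplies C14, C1, C15 and C16.

Step 9
Reactants: 11 4-[(4-methoxybenzyl)oxy]but-2-ynoic acid; 12 5-methyl-2-(2-phenylpropan-2-yl)cyclohexan-1-ol (8-phenylmenthol, the enantiomer that delivers lactone 17 in step 11)
Product: 13 8-phenylmenthyl 4-[(4-methoxybenzyl)oxy]but-2-ynoate
Conditions: DCC, DMAP (cat.), CH2Cl2, 0 °C to rt
Reagents that add atoms: none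
Why: Steglich esterification installs the chiral ester that later shields one face of the acrylate unit.

Step 10
Reactants: 13 8-phenylmenthyl 4-[(4-methoxybenzyl)oxy]but-2-ynoate
Product: 15 8-phenylmenthyl (2Z)-4-[(4-methoxybenzyl)oxy]-2-[(4,4,5,5-tetramethyl-1,3,2-dioxaborolan-2-yl)methyl]but-2-enoate, via alkenylalane 14 (not isolated)
Conditions: i-Bu2AlH, HMPA, THF, 0 °C; then ICH2B(pin), rt
Reagents that add atoms: 2-(iodomethyl)-4,4,5,5-tetramethyl-1,3,2-dioxaborolane, CC1(C)OB(CI)OC1(C)C
Why: syn-1,4-Hydroalumination of the ynoate (hydride to the β-carbon) followed by borylmethylation of the α-alumino acrylate with retention (ate complex, 1,2-shift) should give the allylboronate with CH2OPMB trans to CH2B, the geometry that leads to the anti adduct.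

Step 11
Reactants: 9 methyl (4S,6E,8S,10E)-8-(tert-butyldimethylsilyloxy)-6,10-dimethyl-12-oxo-4-(triethylsilyloxy)dodeca-6,10-dien-2-yn-1-yl carbonate; 15 8-phenylmenthyl (2Z)-4-[(4-methoxybenzyl)oxy]-2-[(4,4,5,5-tetramethyl-1,3,2-dioxaborolan-2-yl)methyl]but-2-enoate
Product: 17 (4S,5S)-5-[(1E,4S,5E,8S)-4-(tert-butyldimethylsilyloxy)-11-(methoxycarbonyloxy)-2,6-dimethyl-8-(triethylsilyloxy)undeca-1,5-dien-9-yn-1-yl]-4-{[(4-methoxybenzyl)oxy]methyl}-3-methylideneoxolan-2-one, via O-boryl hydroxy ester 16 (not isolated)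
Conditions: Sc(OTf)3 (10 mol %), CH2Cl2, −78 to 0 °C; then PPTS (cat.), toluene, 40 °C
Reagents that add atoms: none
Why: In this Lewis-acid-catalysed tandem allylboration–lactonization the closed chair transition state places the CH2OPMB group equatorial, so the anti adduct and hence the trans-lactone (C1, C2) should form stereospecifically, the 8-phenylmenthyl ester deciding the absolute sense and being expelled on ring closure.

Step 12
Reactants: 17 the lactone PMB ether
Product: 18 (4S,5S)-5-[(1E,4S,5E,8S)-4-(tert-butyldimethylsilyloxy)-11-(methoxycarbonyloxy)-2,6-dimethyl-8-(triethylsilyloxy)undeca-1,5-dien-9-yn-1-yl]-4-(hydroxymethyl)-3-methylideneoxolan-2-one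
Conditions: DDQ, CH2Cl2–pH 7 buffer, 0 °C
Reagents that add atoms: none
Why: Oxidative cleavage of the PMB ether should free the C14 alcohol without touching the silyl ethers, the carbonate or the methylene lactone.

Step 13
Reactants: 18 the C14 alcohol
Product: 19 (2S,3R)-2-[(1E,4S,5E,8S)-4-(tert-butyldimethylsilyloxy)-11-(methoxycarbonyloxy)-2,6-dimethyl-8-(triethylsilyloxy)undeca-1,5-dien-9-yn-1-yl]-4-methylidene-5-oxooxolane-3-carbaldehyde (seco-aldehyde; the descriptor at C1 changes by priority only)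
Conditions: Dess–Martin periodinane, NaHCO3, CH2Cl2, 0 °C to rt; used at once
Reagents that add atoms: none
Why: Buffered Dess–Martin oxidation should give the C14 aldehyde without epimerization at C1 or migration of the exocyclic double bond.

Step 14
Reactants: 19 the seco-aldehyde
Product: 21 (1S,2S,3E,6S,7E,10S,14S)-6-(tert-butyldimethylsilyloxy)-14-hydroxy-10-(triethylsilyloxy)-20-norcembra-3,7,15(17)-trien-11-yn-16,2-olide, via allenylindium 20 (not isolated)
Conditions: Pd(dppf)Cl2 (10 mol %), InI (2 equiv), THF–HMPA (4:1), rt; 19 added by syringe pump (final 2 mM)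
Reagents that add atoms: none
Why: Zerovalent palladium (formed from Pd(dppf)Cl2 and InI) ionizes the primary propargylic carbonate in an anti-SN2' sense, CO2 is lost and transmetalation to indium gives the allenylindium 20 with the metal on C11, which adds to the C14 formyl group through a cyclic SE2' transition state, so the new bond can form only at C13 and the C11≡C12 triple bond is returned inside the ring. The closest known reaction type is the Marshall–Tamaru propargylation of aldehydes with propargylic mesylates or carbonates under Pd catalysis with InI or Et2Zn, together with Lewis-acid-promoted allenylstannane–aldehyde closures of 12- and 14-membered homopropargylic alcohols. Ring A closes by exo attack on the aldehyde (14-exo-trig at C14) with the alkyne endocyclic. C14 is set by the C1/C2 stereocentres of the trans-lactone: Felkin–Anh attack anti to the C1–C15 bond, with the formyl oxygen turned toward C2 and on the side from which the C2-borne tether arrives, should give the 1,3-anti relation of C2–O and C14–O, that is (14S). The step needs C13- over C11-attack (secured because the allenylindium is formed regiospecifically and such reagents keep their constitution on the reaction time scale), ionization of the carbonate before the allylic lactone C2–O bond (secured by the much higher reactivity of a primary propargylic carbonate) and ring closure over oligomerization (secured by slow addition), while the TES ether at C10 excludes β-elimination to a butatriene and a second ionization.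

Step 15
Reactants: 21 the cycloalkynol
Product: 22 (1S,2S,3E,6S,7E,10S,11Z,14S)-6-(tert-butyldimethylsilyloxy)-14-hydroxy-12-(tributylstannyl)-10-(triethylsilyloxy)-20-norcembra-3,7,11,15(17)-tetraen-16,2-olide
Conditions: [Cp*RuCl]4 (5 mol %), Bu3SnH, CH2Cl2, rt
Reagents that add atoms: tributyltin hydride, CCCC[SnH](CCCC)CCCC
Why: In this hydroxyl-directed ruthenium-catalysed trans-hydrostannation the free C14–OH (the only protic group) should hydrogen-bond to the chloride ligand and steer tin to the proximal alkyne carbon C12, the trans addition leaving C10 and C13 on opposite sides of the new double bond.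

Step 16
Reactants: 22 the alkenylstannane
Product: 23 (1S,2S,3E,6S,7E,10S,11E,14S)-6-(tert-butyldimethylsilyloxy)-14-hydroxy-10-(triethylsilyloxy)cembra-3,7,11,15(17)-tetraen-16,2-olide
Conditions: Pd(PPh3)4 (15 mol %), copper thiophene-2-carboxylate Cu(O2CC4H3S), [Ph2PO2][NBu4], MeI, DMF, rt
Reagents that add atoms: iodomethane, CI
Why: The copper-assisted methyl-Stille coupling replaces tin by methyl with retention, which should complete the (11E)-trisubstituted olefin with the C20 methyl on C12.

Step 17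
Reactants: 23 the C10 TES ether
Product: 24 (1S,2S,3E,6S,7E,10S,11E,14S)-6-(tert-butyldimethylsilyloxy)-10,14-dihydroxycembra-3,7,11,15(17)-tetraen-16,2-olide
Conditions: PPTS, MeOH–CH2Cl2, 0 °C
Reagents that add atoms: none
Why: Acid-catalysed methanolysis should remove the TES ether selectively, since the secondary TBS ether at C6 is cleaved far more slowly.

Step 18
Reactants: 24 the 10,14-diol
Product: 25 (1S,2S,3E,6S,7E,10S,11E,14S)-10,14-diacetoxy-6-(tert-butyldimethylsilyloxy)cembra-3,7,11,15(17)-tetraen-16,2-olide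
Conditions: Ac2O, pyridine, DMAP (cat.), CH2Cl2, 0 °C to rt
Reagents that add atoms: acetic anhydride, CC(=O)OC(C)=O
Why: Acetylation of both secondary alcohols installs the two acetates of the target in one operation, after all palladium steps so that no allylic acetate is exposed to them.

Step 19
Reactants: 25 the diacetate TBS ether
Product: 26 (1S,2S,3E,6S,7E,10S,11E,14S)-10,14-diacetoxy-6-hydroxycembra-3,7,11,15(17)-tetraen-16,2-olide (CNP0418981.1)
Conditions: HF·pyridine, pyridine, THF, 0 °C to rt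
Reagents that add atoms: none
Why: Buffered fluoride desilylation should free the C6 hydroxyl while the acetates and the α-methylene lactone remain intact.

**Compound list**

1 | but-2-yne-1,4-diol | OCC#CCO | starting material
2 | 4-hydroxybut-2-yn-1-yl methyl carbonate | COC(=O)OCC#CCO | intermediate
3 | methyl 4-oxobut-2-yn-1-yl carbonate | COC(=O)OCC#CC=O | intermediate
4 | 3-methylbut-2-enal (prenal) | CC(C)=CC=O | starting material
5 | tert-butyl(dimethyl){[(1E)-3-methylbuta-1,3-dien-1-yl]oxy}silane | C=C(C)/C=C/O[Si](C)(C)C(C)(C)C | intermediate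
6 | methyl (4S,6E)-4-hydroxy-6-methyl-8-oxooct-6-en-2-yn-1-yl carbonate | O=C/C=C(\C)C[C@H](O)C#CCOC(=O)OC | intermediate
7 | methyl (4S,6E)-6-methyl-8-oxo-4-(triethylsilyloxy)oct-6-en-2-yn-1-yl carbonate | O=C/C=C(\C)C[C@H](O[Si](CC)(CC)CC)C#CCOC(=O)OC | intermediate
8 | methyl (4S,6E,8S,10E)-8-hydroxy-6,10-dimethyl-12-oxo-4-(triethylsilyloxy)dodeca-6,10-dien-2-yn-1-yl carbonate | O=C/C=C(\C)C[C@H](O)/C=C(\C)C[C@H](O[Si](CC)(CC)CC)C#CCOC(=O)OC | intermediate
9 | methyl (4S,6E,8S,10E)-8-(tert-butyldimethylsilyloxy)-6,10-dimethyl-12-oxo-4-(triethylsilyloxy)dodeca-6,10-dien-2-yn-1-yl carbonate | O=C/C=C(\C)C[C@H](O[Si](C)(C)C(C)(C)C)/C=C(\C)C[C@H](O[Si](CC)(CC)CC)C#CCOC(=O)OC | intermediate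
10 | 1-methoxy-4-[(prop-2-yn-1-yloxy)methyl]benzene (PMB propargyl ether) | C#CCOCc1ccc(OC)cc1 | starting material
11 | 4-[(4-methoxybenzyl)oxy]but-2-ynoic acid | OC(=O)C#CCOCc1ccc(OC)cc1 | intermediate
12 | 5-methyl-2-(2-phenylpropan-2-yl)cyclohexan-1-ol (8-phenylmenthol, one enantiomer; its stereocentres are left unspecified in the SMILES of 12–16) | CC(C)(c1ccccc1)C2CCC(C)CC2O | starting material
13 | 8-phenylmenthyl 4-[(4-methoxybenzyl)oxy]but-2-ynoate | CC(C)(c1ccccc1)C2CCC(C)CC2OC(=O)C#CCOCc3ccc(OC)cc3 | intermediate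
14 | 8-phenylmenthyl (2E)-2-(diisobutylalumanyl)-4-[(4-methoxybenzyl)oxy]but-2-enoate (alkenylalane, H cis to Al) | CC(C)(c1ccccc1)C2CCC(C)CC2OC(=O)/C([Al](CC(C)C)CC(C)C)=C\COCc3ccc(OC)cc3 | intermediate
15 | 8-phenylmenthyl (2Z)-4-[(4-methoxybenzyl)oxy]-2-[(4,4,5,5-tetramethyl-1,3,2-dioxaborolan-2-yl)methyl]but-2-enoate | CC(C)(c1ccccc1)C2CCC(C)CC2OC(=O)/C(CB3OC(C)(C)C(C)(C)O3)=C\COCc4ccc(OC)cc4 | intermediate
16 | open-chain (1S,2S) anti adduct: 8-phenylmenthyl acrylate carrying C1 (CH2OPMB) and C2 (O-pinacolboryl) | CC(C)(c1ccccc1)C2CCC(C)CC2OC(=O)C(=C)[C@@H](COCc3ccc(OC)cc3)[C@@H](OB4OC(C)(C)C(C)(C)O4)/C=C(\C)C[C@H](O[Si](C)(C)C(C)(C)C)/C=C(\C)C[C@H](O[Si](CC)(CC)CC)C#CCOC(=O)OC | intermediate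
17 | (4S,5S)-5-[(1E,4S,5E,8S)-4-(tert-butyldimethylsilyloxy)-11-(methoxycarbonyloxy)-2,6-dimethyl-8-(triethylsilyloxy)undeca-1,5-dien-9-yn-1-yl]-4-{[(4-methoxybenzyl)oxy]methyl}-3-methylideneoxolan-2-one | C=C1C(=O)O[C@@H](/C=C(\C)C[C@H](O[Si](C)(C)C(C)(C)C)/C=C(\C)C[C@H](O[Si](CC)(CC)CC)C#CCOC(=O)OC)[C@@H]1COCc2ccc(OC)cc2 | intermediate
18 | (4S,5S)-5-[the same undecadienynyl chain]-4-(hydroxymethyl)-3-methylideneoxolan-2-one | C=C1C(=O)O[C@@H](/C=C(\C)C[C@H](O[Si](C)(C)C(C)(C)C)/C=C(\C)C[C@H](O[Si](CC)(CC)CC)C#CCOC(=O)OC)[C@@H]1CO | intermediate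
19 | (2S,3R)-2-[the same undecadienynyl chain]-4-methylidene-5-oxooxolane-3-carbaldehyde (seco-aldehyde) | C=C1C(=O)O[C@@H](/C=C(\C)C[C@H](O[Si](C)(C)C(C)(C)C)/C=C(\C)C[C@H](O[Si](CC)(CC)CC)C#CCOC(=O)OC)[C@@H]1C=O | intermediate
20 | allenylindium of 19: C11 carries In(I)(OMe), C11=C12=C13H2 | C=C1C(=O)O[C@@H](/C=C(\C)C[C@H](O[Si](C)(C)C(C)(C)C)/C=C(\C)C[C@H](O[Si](CC)(CC)CC)C(=C=C)[In](I)OC)[C@@H]1C=O | intermediate
21 | (1S,2S,3E,6S,7E,10S,14S)-6-(tert-butyldimethylsilyloxy)-14-hydroxy-10-(triethylsilyloxy)-20-norcembra-3,7,15(17)-trien-11-yn-16,2-olide | C=C1C(=O)O[C@H]2/C=C(\C)C[C@H](O[Si](C)(C)C(C)(C)C)/C=C(\C)C[C@H](O[Si](CC)(CC)CC)C#CC[C@H](O)[C@H]12 | intermediate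
22 | (1S,2S,3E,6S,7E,10S,11Z,14S)-6-(tert-butyldimethylsilyloxy)-14-hydroxy-12-(tributylstannyl)-10-(triethylsilyloxy)-20-norcembra-3,7,11,15(17)-tetraen-16,2-olide | C=C1C(=O)O[C@H]2/C=C(\C)C[C@H](O[Si](C)(C)C(C)(C)C)/C=C(\C)C[C@H](O[Si](CC)(CC)CC)/C=C(\[Sn](CCCC)(CCCC)CCCC)C[C@H](O)[C@H]12 | intermediate
23 | (1S,2S,3E,6S,7E,10S,11E,14S)-6-(tert-butyldimethylsilyloxy)-14-hydroxy-10-(triethylsilyloxy)cembra-3,7,11,15(17)-tetraen-16,2-olide | C=C1C(=O)O[C@H]2/C=C(\C)C[C@H](O[Si](C)(C)C(C)(C)C)/C=C(\C)C[C@H](O[Si](CC)(CC)CC)/C=C(\C)C[C@H](O)[C@H]12 | intermediate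
24 | (1S,2S,3E,6S,7E,10S,11E,14S)-6-(tert-butyldimethylsilyloxy)-10,14-dihydroxycembra-3,7,11,15(17)-tetraen-16,2-olide | C=C1C(=O)O[C@H]2/C=C(\C)C[C@H](O[Si](C)(C)C(C)(C)C)/C=C(\C)C[C@H](O)/C=C(\C)C[C@H](O)[C@H]12 | intermediate
25 | (1S,2S,3E,6S,7E,10S,11E,14S)-10,14-diacetoxy-6-(tert-butyldimethylsilyloxy)cembra-3,7,11,15(17)-tetraen-16,2-olide | C=C1C(=O)O[C@H]2/C=C(\C)C[C@H](O[Si](C)(C)C(C)(C)C)/C=C(\C)C[C@H](OC(C)=O)/C=C(\C)C[C@H](OC(C)=O)[C@H]12 | intermediate
26 | (1S,2S,3E,6S,7E,10S,11E,14S)-10,14-diacetoxy-6-hydroxycembra-3,7,11,15(17)-tetraen-16,2-olide (CNP0418981.1) | C=C1C(=O)O[C@H]2/C=C(\C)C[C@H](O)/C=C(\C)C[C@H](OC(C)=O)/C=C(\C)C[C@H](OC(C)=O)[C@H]12 | target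

**Summary**

Total step count: 19. Longest linear sequence: 15 steps (1, 2, 4, 5, 6, 7, 11, 12, 13, 14, 15, 16, 17, 18, 19).

Steps most likely to fail:

Step 14. The facial bias of the C14 formyl group may be weak or reversed, because the 1,2- and 1,3-preferences of the lactone need not reinforce each other in a macrocyclic transition state; oligomerization also competes with ring closure. Fallback: setting out from 19, the same ring closure is run and the (14R)-alcohol, the 14-epimer of 21 F1, is taken on. A Mitsunobu reaction (PPh3, DIAD, HCO2H, toluene, 0 °C) inverts C14 to the (14S)-formate of 21 F2, and KHCO3 in MeOH–H2O at 0 °C returns 21. C14 is then fixed by SN2 inversion instead of by substrate-controlled addition.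

Step 11. The ester auxiliary may discriminate the faces of the allyl unit poorly, giving the (1R,2R)-lactone diastereomer, which is hard to separate because C6 and C10 are remote; lactonization of the hindered ester may also be slow, with loss of the TES group under prolonged acid. Fallback: setting out from 10 (and using 9), 10 is acylated (n-BuLi, ClCO2Me) to methyl 4-[(4-methoxybenzyl)oxy]but-2-ynoate F3. F3 is converted as in step 10 into methyl (2Z)-4-[(4-methoxybenzyl)oxy]-2-[(4,4,5,5-tetramethyl-1,3,2-dioxaborolan-2-yl)methyl]but-2-enoate F4. F4 is added to 9 under a chiral BINOL-derived phosphoric acid (TRIP, 10 mol %, toluene, −30 °C) to the O-boryl methyl ester adduct F5, which lactonizes (PPTS) to 17. Catalyst control replaces auxiliary control, and the small methyl ester closes the lactone readily.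

Step 4 (the same reaction recurs in step 6). The aldehyde-derived dienol ether may give low enantioselectivity, α- instead of γ-attack, or erosion of the enal geometry. Fallback: setting out from 3, 3-methylbut-2-enoyl chloride and morpholine give 3-methyl-1-(morpholin-4-yl)but-2-en-1-one F6. LiN(i-Pr)2 and TBSCl convert F6 into 4-[1-(tert-butyldimethylsilyloxy)-3-methylbuta-1,3-dien-1-yl]morpholine F7. SiCl4 with a chiral bisphosphoramide catalyst (CH2Cl2, −78 °C) adds F7 to 3 to give methyl (4S,6E)-4-hydroxy-6-methyl-8-(morpholin-4-yl)-8-oxooct-6-en-2-yn-1-yl carbonate F8. TESCl and imidazole give its triethylsilyl ether F9, and Cp2Zr(H)Cl (THF, rt) reduces the tertiary amide to the enal and returns 7. The same detour would serve step 6.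

Further compounds
F1 | step 14 | (1S,2S,3E,6S,7E,10S,14R)-6-(tert-butyldimethylsilyloxy)-14-hydroxy-10-(triethylsilyloxy)-20-norcembra-3,7,15(17)-trien-11-yn-16,2-olide (14-epimer of 21) | C=C1C(=O)O[C@H]2/C=C(\C)C[C@H](O[Si](C)(C)C(C)(C)C)/C=C(\C)C[C@H](O[Si](CC)(CC)CC)C#CC[C@@H](O)[C@H]12
F2 | step 14 | (14S)-formate of 21 | C=C1C(=O)O[C@H]2/C=C(\C)C[C@H](O[Si](C)(C)C(C)(C)C)/C=C(\C)C[C@H](O[Si](CC)(CC)CC)C#CC[C@H](OC=O)[C@H]12
F3 | step 11 | methyl 4-[(4-methoxybenzyl)oxy]but-2-ynoate | COC(=O)C#CCOCc1ccc(OC)cc1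
F4 | step 11 | methyl (2Z)-4-[(4-methoxybenzyl)oxy]-2-[(4,4,5,5-tetramethyl-1,3,2-dioxaborolan-2-yl)methyl]but-2-enoate | COC(=O)/C(CB1OC(C)(C)C(C)(C)O1)=C\COCc1ccc(OC)cc1
F5 | step 11 | O-boryl methyl ester adduct (open-chain (1S,2S) anti adduct of 9 and F4) | COC(=O)C(=C)[C@@H](COCc1ccc(OC)cc1)[C@@H](OB2OC(C)(C)C(C)(C)O2)/C=C(\C)C[C@H](O[Si](C)(C)C(C)(C)C)/C=C(\C)C[C@H](O[Si](CC)(CC)CC)C#CCOC(=O)OC
F6 | step 4 | 3-methyl-1-(morpholin-4-yl)but-2-en-1-one | CC(C)=CC(=O)N1CCOCC1
F7 | step 4 | 4-[1-(tert-butyldimethylsilyloxy)-3-methylbuta-1,3-dien-1-yl]morpholine (ketene aminal geometry not defined) | C=C(C)C=C(O[Si](C)(C)C(C)(C)C)N1CCOCC1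
F8 | step 4 | methyl (4S,6E)-4-hydroxy-6-methyl-8-(morpholin-4-yl)-8-oxooct-6-en-2-yn-1-yl carbonate | O=C(/C=C(\C)C[C@H](O)C#CCOC(=O)OC)N1CCOCC1
F9 | step 4 | methyl (4S,6E)-6-methyl-8-(morpholin-4-yl)-8-oxo-4-(triethylsilyloxy)oct-6-en-2-yn-1-yl carbonate | O=C(/C=C(\C)C[C@H](O[Si](CC)(CC)CC)C#CCOC(=O)OC)N1CCOCC1
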